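**Retrosynthetic overview**
- The target is reached by desilylation of O9 from a TBS-protected lactone; both rings are closed in one flask from an open-chain C15 enal–allylboronate that already carries the complete C8 ester.
- Ring order as in the biosynthesis: first the ten-membered carbocycle by C6–C7 bond formation between the two ends of a (2E,6Z)-farnesane-type chain (the germacrene-forming bond), then the 6,12-lactone by attack of the new O6 on C12. This is done as a chiral-phosphoric-acid-catalysed intramolecular allylboration/lactonisation that sets C6 and C7 (cis fusion).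
- The seco-chain comes from an E-selective Wittig reaction of a C7 aldehyde with a CH2Bpin-bearing stabilised ylide; the C8 ester comes from Steglich coupling with the stearoyloxy acid, made from (R)-methylsuccinic acid mono-tert-butyl ester.
- C9–C10 is made by Nozaki–Hiyama–Kishi coupling of a (Z)-alkenyl iodide (from geranyl acetate) with (S)-glyceraldehyde acetonide (C8 from the pool, C9 by Felkin control).

Assumption: atom labels C1–C15 follow germacrane numbering; the SMILES is read as the 6,12-cis-fused (6S,7S,8S,9R), 1(10)Z,4E isomer with an (R)-configured side chain, i.e. (3aS,4S,5R,6Z,10E,11aS) in cyclodeca[b]furan numbering.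

**Route**

Step 1
Reactants: 1 geranyl acetate
Product: 4 (2E)-3-methyl-6-oxohex-2-en-1-yl acetate, via 6,7-epoxygeranyl acetate 2 (not isolated), via 6,7-dihydroxy-6,7-dihydrogeranyl acetate 3 (not isolated)
Conditions: mCPBA, CH2Cl2, 0 °C; then H5IO6, THF/H2O, 0 °C → rt
Reagents that add atoms: mCPBA, O=C(OO)c1cccc(Cl)c1
Why: Prilezhaev epoxidation selects the electron-rich 6,7-alkene (the 2,3-alkene is deactivated by the allylic acetate), and periodic acid opens the epoxide to the diol and cleaves it (Malaprade glycol cleavage), leaving the 2E alkene untouched.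

Step 2
Reactants: 4 (2E)-3-methyl-6-oxohex-2-en-1-yl acetate
Product: 6 (2E,6Z)-7-iodo-3-methylocta-2,6-dien-1-ol, via (2E,6Z)-7-iodo-3-methylocta-2,6-dien-1-yl acetate 5 (not isolated)
Conditions: [EtPPh3]I, n-BuLi, THF, 0 °C; I2, −78 °C; NaHMDS, −78 °C; then 4, −78 → −20 °C; then K2CO3 (cat.), MeOH, rt
Reagents that add atoms: ethyltriphenylphosphonium iodide, CC[P+](c1ccccc1)(c1ccccc1)c1ccccc1.[I-]; iodine, II
Why: Wittig olefination with the α-iodoethylidene ylide (Stork–Zhao-type iodo-olefination) is kinetically cis-selective and places iodine cis to the chain, which sets the 1(10)Z geometry; carbonate-catalysed transesterification then frees the allylic alcohol.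

Step 3
Reactants: 6 (2E,6Z)-7-iodo-3-methylocta-2,6-dien-1-ol; 7 (4S)-2,2-dimethyl-1,3-dioxolane-4-carbaldehyde
Product: 8 (1R,2Z,6E)-1-[(4S)-2,2-dimethyl-1,3-dioxolan-4-yl]-2,6-dimethylocta-2,6-diene-1,8-diol
Conditions: CrCl2 (6 equiv), NiCl2 (2 mol %), 7 (2 equiv), DMSO, rt
Reagents that add atoms: none
Why: Nozaki–Hiyama–Kishi coupling: the alkenylchromium(III) species keeps the trisubstituted Z geometry, tolerates the free hydroxyl and adds to the α-alkoxy aldehyde in the non-chelated Felkin–Anh sense, giving the 8,9-anti (erythro) pattern, i.e. the (9R) carbinol from the (S) centre of 7 (minor syn epimer removed by chromatography).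

Step 4
Reactants: 8 (1R,2Z,6E)-1-[(4S)-2,2-dimethyl-1,3-dioxolan-4-yl]-2,6-dimethylocta-2,6-diene-1,8-diol
Product: 9 (2E,6Z,8R)-8-[(4S)-2,2-dimethyl-1,3-dioxolan-4-yl]-8-hydroxy-3,7-dimethylocta-2,6-dienal
Conditions: TEMPO (10 mol %), PhI(OAc)2, CH2Cl2, rt
Reagents that add atoms: none
Why: Oxoammonium-catalysed (TEMPO/PhI(OAc)2) oxidation is selective for the primary allylic alcohol over the hindered secondary one and gives the E-enal without touching the acetonide.

Step 5
Reactants: 9 (2E,6Z,8R)-8-[(4S)-2,2-dimethyl-1,3-dioxolan-4-yl]-8-hydroxy-3,7-dimethylocta-2,6-dienal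
Product: 10 (2E,6Z,8R)-8-[(tert-butyldimethylsilyl)oxy]-8-[(4S)-2,2-dimethyl-1,3-dioxolan-4-yl]-3,7-dimethylocta-2,6-dienal
Conditions: TBSOTf, 2,6-lutidine, CH2Cl2, −78 → 0 °C
Reagents that add atoms: tert-butyldimethylsilyl triflate, CC(C)(C)[Si](C)(C)OS(=O)(=O)C(F)(F)F
Why: Silylation of the only free hydroxyl with the reactive silyl triflate protects O9 so that O8 can later be acylated alone.

Step 6
Reactants: 10 (2E,6Z,8R)-8-[(tert-butyldimethylsilyl)oxy]-8-[(4S)-2,2-dimethyl-1,3-dioxolan-4-yl]-3,7-dimethylocta-2,6-dienal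
Product: 11 (2E,6Z,8R,9S)-8-[(tert-butyldimethylsilyl)oxy]-9,10-dihydroxy-3,7-dimethyldeca-2,6-dienal
Conditions: AcOH/H2O/THF (3:1:1), 40 °C
Reagents that add atoms: none
Why: Mild acid-catalysed acetal hydrolysis cleaves the terminal isopropylidene group while the secondary TBS ether and the enal survive.

Step 7
Reactants: 11 (2E,6Z,8R,9S)-8-[(tert-butyldimethylsilyl)oxy]-9,10-dihydroxy-3,7-dimethyldeca-2,6-dienal
Product: 12 (2E,6Z,8R,9S)-8-[(tert-butyldimethylsilyl)oxy]-9-hydroxy-3,7-dimethyl-10-[(triethylsilyl)oxy]deca-2,6-dienal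
Conditions: TESCl (1.05 equiv), imidazole, CH2Cl2, −78 °C
Reagents that add atoms: chlorotriethylsilane, CC[Si](CC)(CC)Cl
Why: Kinetic silylation at low temperature selects the primary over the flanked secondary hydroxyl, leaving O8 as the only free OH.

Step 8
Reactants: 13 (2R)-4-tert-butoxy-2-methyl-4-oxobutanoic acid
Product: 14 tert-butyl (3R)-4-hydroxy-3-methylbutanoate
Conditions: BH3·SMe2, THF, 0 °C → rt; H2O
Reagents that add atoms: none
Why: Borane reduces the carboxylic acid chemoselectively in the presence of the tert-butyl ester; the stereocentre is not involved and stays R.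

Step 9
Reactants: 14 tert-butyl (3R)-4-hydroxy-3-methylbutanoate
Product: 15 tert-butyl (3R)-3-methyl-4-(octadecanoyloxy)butanoate
Conditions: stearoyl chloride, pyridine, DMAP (cat.), CH2Cl2, 0 °C → rt
Reagents that add atoms: octadecanoyl chloride, CCCCCCCCCCCCCCCCCC(=O)Cl
Why: DMAP-catalysed acylation of the primary alcohol with the acid chloride installs the stearate.

Step 10
Reactants: 15 tert-butyl (3R)-3-methyl-4-(octadecanoyloxy)butanoate
Product: 16 (3R)-3-methyl-4-(octadecanoyloxy)butanoic acid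
Conditions: TFA/CH2Cl2 (1:4), rt
Reagents that add atoms: none
Why: Acidolysis of the tert-butyl ester (E1 loss of isobutene) leaves the primary stearate intact.

Step 11
Reactants: 12 (2E,6Z,8R,9S)-8-[(tert-butyldimethylsilyl)oxy]-9-hydroxy-3,7-dimethyl-10-[(triethylsilyl)oxy]deca-2,6-dienal; 16 (3R)-3-methyl-4-(octadecanoyloxy)butanoic acid
Product: 17 (2S,3R,4Z,8E)-3-[(tert-butyldimethylsilyl)oxy]-4,8-dimethyl-10-oxo-1-[(triethylsilyl)oxy]deca-4,8-dien-2-yl (3R)-3-methyl-4-(octadecanoyloxy)butanoate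
Conditions: DCC, DMAP, CH2Cl2, 0 °C → rt
Reagents that add atoms: none
Why: Steglich esterification of the single free secondary hydroxyl installs the complete C8 side chain with retention at C8.

Step 12
Reactants: 17 (2S,3R,4Z,8E)-3-[(tert-butyldimethylsilyl)oxy]-4,8-dimethyl-10-oxo-1-[(triethylsilyl)oxy]deca-4,8-dien-2-yl (3R)-3-methyl-4-(octadecanoyloxy)butanoate
Product: 18 (2R,3R,4Z,8E)-3-[(tert-butyldimethylsilyl)oxy]-4,8-dimethyl-1,10-dioxodeca-4,8-dien-2-yl (3R)-3-methyl-4-(octadecanoyloxy)butanoate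
Conditions: (COCl)2, DMSO, CH2Cl2, −78 → −40 °C; Et3N, −78 → 0 °C; used crude
Reagents that add atoms: none
Why: Swern oxidation converts a primary triethylsilyl ether directly into the aldehyde while the secondary TBS ether is inert; the low temperature avoids epimerisation of the α-acyloxy aldehyde (the 2R label is a CIP priority change only).

Step 13
Reactants: 19 methyl (triphenyl-λ5-phosphanylidene)acetate
Product: 21 methyl 3-(4,4,5,5-tetramethyl-1,3,2-dioxaborolan-2-yl)-2-(triphenyl-λ5-phosphanylidene)propanoate, via alkylated phosphonium iodide 20 (not isolated)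
Conditions: ICH2Bpin (1 equiv), 19 (2 equiv), toluene, 60 °C; filter off phosphonium salt
Reagents that add atoms: 2-(iodomethyl)-4,4,5,5-tetramethyl-1,3,2-dioxaborolane, ICB1OC(C)(C)C(C)(C)O1
Why: Proposed new method: C-alkylation of the stabilised ylide by the α-iodo boronate (attack at boron to an ate complex, then 1,2-shift with loss of iodide, as in Matteson substitutions of halomethylboronates) gives salt 20, which a second equivalent of 19 deprotonates (transylidation); the closest known reaction type is the Bestmann alkylation/transylidation of ester-stabilised phosphoranes with reactive alkyl halides.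

Step 14
Reactants: 18 (2R,3R,4Z,8E)-3-[(tert-butyldimethylsilyl)oxy]-4,8-dimethyl-1,10-dioxodeca-4,8-dien-2-yl (3R)-3-methyl-4-(octadecanoyloxy)butanoate; 21 methyl 3-(4,4,5,5-tetramethyl-1,3,2-dioxaborolan-2-yl)-2-(triphenyl-λ5-phosphanylidene)propanoate
Product: 22 methyl (2E,4S,5R,6Z,10E)-5-[(tert-butyldimethylsilyl)oxy]-6,10-dimethyl-4-{[(3R)-3-methyl-4-(octadecanoyloxy)butanoyl]oxy}-12-oxo-2-[(4,4,5,5-tetramethyl-1,3,2-dioxaborolan-2-yl)methyl]dodeca-2,6,10-trienoate
Conditions: 21 (1.3 equiv), CH2Cl2, rt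
Reagents that add atoms: none
Why: Wittig olefination with an α-substituted ester-stabilised ylide is E-selective (C8 trans to CO2Me, cis to CH2B) and chemoselective for the aliphatic α-acyloxy aldehyde over the unreactive β,β-disubstituted enal.

Step 15
Reactants: 22 methyl (2E,4S,5R,6Z,10E)-5-[(tert-butyldimethylsilyl)oxy]-6,10-dimethyl-4-{[(3R)-3-methyl-4-(octadecanoyloxy)butanoyl]oxy}-12-oxo-2-[(4,4,5,5-tetramethyl-1,3,2-dioxaborolan-2-yl)methyl]dodeca-2,6,10-trienoate
Product: 24 (3aS,4S,5R,6Z,10E,11aS)-5-[(tert-butyldimethylsilyl)oxy]-6,10-dimethyl-3-methylidene-2-oxo-2,3,3a,4,5,8,9,11a-octahydrocyclodeca[b]furan-4-yl (3R)-3-methyl-4-(octadecanoyloxy)butanoate, via macrocyclic pinacol borate 23 (not isolated)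
Conditions: (R)-TRIP (10 mol %), 4 Å MS, toluene (1 mM), rt → 40 °C; then PPTS (cat.), 40 °C
Reagents that add atoms: none
Why: Proposed new method: a macrocyclising, Brønsted-acid-catalysed allylboration–lactonisation; the (E)-allylboronate (C8 cis to CH2B, i.e. Z-crotyl type) adds to the enal through a closed Zimmerman–Traxler chair with C5 equatorial and C8 axial, which forms the C6–C7 bond of the ten-membered ring and fixes the syn C6/C7 relationship (cis ring fusion), (R)-TRIP activates the boronate by hydrogen bonding to a pinacol oxygen and is expected, by analogy with aryl and alkenyl aldehydes, to direct C7 to the Re face of the aldehyde (6S, hence 7S) with C6–C7–C8–C9 antiperiplanar, and borate 23 then acylates itself on the methyl ester to close the lactone; the closest known reaction types are the intermolecular allylboration of aldehydes by 2-alkoxycarbonyl allylboronates to cis-β,γ-disubstituted α-methylene-γ-butyrolactones and the chiral-phosphoric-acid-catalysed allylboration of aldehydes with pinacol allylboronates, and only weak acids are used so that the allylic C6–O bond is not ionised.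

Step 16
Reactants: 24 (3aS,4S,5R,6Z,10E,11aS)-5-[(tert-butyldimethylsilyl)oxy]-6,10-dimethyl-3-methylidene-2-oxo-2,3,3a,4,5,8,9,11a-octahydrocyclodeca[b]furan-4-yl (3R)-3-methyl-4-(octadecanoyloxy)butanoate
Product: 25 (3aS,4S,5R,6Z,10E,11aS)-5-hydroxy-6,10-dimethyl-3-methylidene-2-oxo-2,3,3a,4,5,8,9,11a-octahydrocyclodeca[b]furan-4-yl (3R)-3-methyl-4-(octadecanoyloxy)butanoate
Conditions: HF·pyridine, pyridine, THF, 0 °C → rt
Reagents that add atoms: none
Why: Buffered fluoride desilylation frees the C9 hydroxyl without acyl migration or attack on the α-methylene lactone.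

**Compound list**
1 | geranyl acetate, (2E)-3,7-dimethylocta-2,6-dien-1-yl acetate | CC(C)=CCC/C(C)=C/COC(C)=O | starting material
2 | 6,7-epoxygeranyl acetate (racemic) | CC1(C)OC1CC/C(C)=C/COC(C)=O | intermediate
3 | 6,7-dihydroxy-6,7-dihydrogeranyl acetate (racemic) | CC(C)(O)C(O)CC/C(C)=C/COC(C)=O | intermediate
4 | (2E)-3-methyl-6-oxohex-2-en-1-yl acetate | O=CCC/C(C)=C/COC(C)=O | intermediate
5 | (2E,6Z)-7-iodo-3-methylocta-2,6-dien-1-yl acetate | CC(=O)OC/C=C(\C)CC/C=C(/C)I | intermediate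
6 | (2E,6Z)-7-iodo-3-methylocta-2,6-dien-1-ol | OC/C=C(\C)CC/C=C(/C)I | intermediate
7 | (4S)-2,2-dimethyl-1,3-dioxolane-4-carbaldehyde, (S)-glyceraldehyde acetonide, freshly distilled | O=C[C@@H]1COC(C)(C)O1 | starting material
8 | (1R,2Z,6E)-1-[(4S)-2,2-dimethyl-1,3-dioxolan-4-yl]-2,6-dimethylocta-2,6-diene-1,8-diol | OC/C=C(\C)CC/C=C(/C)[C@@H](O)[C@@H]1COC(C)(C)O1 | intermediate
9 | (2E,6Z,8R)-8-[(4S)-2,2-dimethyl-1,3-dioxolan-4-yl]-8-hydroxy-3,7-dimethylocta-2,6-dienal | O=C/C=C(\C)CC/C=C(/C)[C@@H](O)[C@@H]1COC(C)(C)O1 | intermediate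
10 | (2E,6Z,8R)-8-[(tert-butyldimethylsilyl)oxy]-8-[(4S)-2,2-dimethyl-1,3-dioxolan-4-yl]-3,7-dimethylocta-2,6-dienal | O=C/C=C(\C)CC/C=C(/C)[C@@H](O[Si](C)(C)C(C)(C)C)[C@@H]1COC(C)(C)O1 | intermediate
11 | (2E,6Z,8R,9S)-8-[(tert-butyldimethylsilyl)oxy]-9,10-dihydroxy-3,7-dimethyldeca-2,6-dienal | O=C/C=C(\C)CC/C=C(/C)[C@@H](O[Si](C)(C)C(C)(C)C)[C@@H](O)CO | intermediate
12 | (2E,6Z,8R,9S)-8-[(tert-butyldimethylsilyl)oxy]-9-hydroxy-3,7-dimethyl-10-[(triethylsilyl)oxy]deca-2,6-dienal | O=C/C=C(\C)CC/C=C(/C)[C@@H](O[Si](C)(C)C(C)(C)C)[C@@H](O)CO[Si](CC)(CC)CC | intermediate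
13 | (2R)-4-tert-butoxy-2-methyl-4-oxobutanoic acid | CC(C)(C)OC(=O)C[C@@H](C)C(=O)O | starting material
14 | tert-butyl (3R)-4-hydroxy-3-methylbutanoate | CC(C)(C)OC(=O)C[C@@H](C)CO | intermediate
15 | tert-butyl (3R)-3-methyl-4-(octadecanoyloxy)butanoate | CC(C)(C)OC(=O)C[C@@H](C)COC(=O)CCCCCCCCCCCCCCCCC | intermediate
16 | (3R)-3-methyl-4-(octadecanoyloxy)butanoic acid | OC(=O)C[C@@H](C)COC(=O)CCCCCCCCCCCCCCCCC | intermediate
17 | (2S,3R,4Z,8E)-3-[(tert-butyldimethylsilyl)oxy]-4,8-dimethyl-10-oxo-1-[(triethylsilyl)oxy]deca-4,8-dien-2-yl (3R)-3-methyl-4-(octadecanoyloxy)butanoate | O=C/C=C(\C)CC/C=C(/C)[C@@H](O[Si](C)(C)C(C)(C)C)[C@@H](OC(=O)C[C@@H](C)COC(=O)CCCCCCCCCCCCCCCCC)CO[Si](CC)(CC)CC | intermediate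
18 | (2R,3R,4Z,8E)-3-[(tert-butyldimethylsilyl)oxy]-4,8-dimethyl-1,10-dioxodeca-4,8-dien-2-yl (3R)-3-methyl-4-(octadecanoyloxy)butanoate | O=C/C=C(\C)CC/C=C(/C)[C@@H](O[Si](C)(C)C(C)(C)C)[C@@H](OC(=O)C[C@@H](C)COC(=O)CCCCCCCCCCCCCCCCC)C=O | intermediate
19 | methyl (triphenyl-λ5-phosphanylidene)acetate | COC(=O)C=P(c1ccccc1)(c1ccccc1)c1ccccc1 | starting material
20 | [1-methoxy-1-oxo-3-(4,4,5,5-tetramethyl-1,3,2-dioxaborolan-2-yl)propan-2-yl]triphenylphosphonium iodide | COC(=O)C(CB1OC(C)(C)C(C)(C)O1)[P+](c1ccccc1)(c1ccccc1)c1ccccc1.[I-] | intermediate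
21 | methyl 3-(4,4,5,5-tetramethyl-1,3,2-dioxaborolan-2-yl)-2-(triphenyl-λ5-phosphanylidene)propanoate | COC(=O)C(CB1OC(C)(C)C(C)(C)O1)=P(c1ccccc1)(c1ccccc1)c1ccccc1 | intermediate
22 | methyl (2E,4S,5R,6Z,10E)-5-[(tert-butyldimethylsilyl)oxy]-6,10-dimethyl-4-{[(3R)-3-methyl-4-(octadecanoyloxy)butanoyl]oxy}-12-oxo-2-[(4,4,5,5-tetramethyl-1,3,2-dioxaborolan-2-yl)methyl]dodeca-2,6,10-trienoate | O=C/C=C(\C)CC/C=C(/C)[C@@H](O[Si](C)(C)C(C)(C)C)[C@@H](OC(=O)C[C@@H](C)COC(=O)CCCCCCCCCCCCCCCCC)/C=C(\CB1OC(C)(C)C(C)(C)O1)C(=O)OC | intermediate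
23 | methyl 2-[(1S,2S,3R,4Z,8E,10S)-3-[(tert-butyldimethylsilyl)oxy]-4,8-dimethyl-2-{[(3R)-3-methyl-4-(octadecanoyloxy)butanoyl]oxy}-10-[(4,4,5,5-tetramethyl-1,3,2-dioxaborolan-2-yl)oxy]cyclodeca-4,8-dien-1-yl]prop-2-enoate | CC1(C)OB(O[C@H]2/C=C(\C)CC/C=C(/C)[C@@H](O[Si](C)(C)C(C)(C)C)[C@@H](OC(=O)C[C@@H](C)COC(=O)CCCCCCCCCCCCCCCCC)[C@H]2C(=C)C(=O)OC)OC1(C)C | intermediate
24 | (3aS,4S,5R,6Z,10E,11aS)-5-[(tert-butyldimethylsilyl)oxy]-6,10-dimethyl-3-methylidene-2-oxo-2,3,3a,4,5,8,9,11a-octahydrocyclodeca[b]furan-4-yl (3R)-3-methyl-4-(octadecanoyloxy)butanoate | C=C1C(=O)O[C@H]2/C=C(\C)CC/C=C(/C)[C@@H](O[Si](C)(C)C(C)(C)C)[C@@H](OC(=O)C[C@@H](C)COC(=O)CCCCCCCCCCCCCCCCC)[C@@H]12 | intermediate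
25 | (3aS,4S,5R,6Z,10E,11aS)-5-hydroxy-6,10-dimethyl-3-methylidene-2-oxo-2,3,3a,4,5,8,9,11a-octahydrocyclodeca[b]furan-4-yl (3R)-3-methyl-4-(octadecanoyloxy)butanoate (CNP0114940.1) | C=C1C(=O)O[C@H]2/C=C(\C)CC/C=C(/C)[C@@H](O)[C@@H](OC(=O)C[C@@H](C)COC(=O)CCCCCCCCCCCCCCCCC)[C@@H]12 | target

**Step count**
Total: 16 steps (main line 12, side-chain acid 3, ylide 1).
Longest linear sequence: 12 steps (1, 2, 3, 4, 5, 6, 7, 11, 12, 14, 15, 16, from geranyl acetate).

**Three steps most likely to fail**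

Step 15 (macrocyclising allylboration–lactonisation). The risks are oligomerisation and a mismatch between the catalyst-preferred aldehyde face and the ring conformation imposed by C8/C9. The fallback changes the ring closure to an allylsilane (Hosomi–Sakurai) cyclisation with an open transition state. It sets out from dialdehyde 18: a Horner–Wadsworth–Emmons reaction with ethyl 2-(diethoxyphosphoryl)-3-(trimethylsilyl)propanoate (NaH, THF, −78 °C) gives, after separation of the geometric isomers, ethyl (2Z,4S,5R,6Z,10E)-5-[(tert-butyldimethylsilyl)oxy]-6,10-dimethyl-4-{[(3R)-3-methyl-4-(octadecanoyloxy)butanoyl]oxy}-12-oxo-2-[(trimethylsilyl)methyl]dodeca-2,6,10-trienoate F5 (C4 cis to CH2Si). Catalytic TBAF in THF at high dilution then forms the same C6–C7 bond, the alkoxide lactonises in the flask, and the route is rejoined at lactone 24.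

Step 14 (Wittig reaction with the new boryl ylide; step 13 shares the risk). The ylide may be hard to make or may add slowly or with poor E/Z control. The fallback builds the allylboronate by Morita–Baylis–Hillman chemistry and sets out from 18. DABCO-catalysed addition of methyl acrylate to the aliphatic aldehyde gives methyl (4S,5R,6Z,10E)-5-[(tert-butyldimethylsilyl)oxy]-3-hydroxy-6,10-dimethyl-2-methylidene-4-{[(3R)-3-methyl-4-(octadecanoyloxy)butanoyl]oxy}-12-oxododeca-6,10-dienoate F3 (both C3 epimers). Acetylation (Ac2O, pyridine, 0 °C) gives the corresponding 3-acetate F4. Pd2(dba)3-catalysed SN2′ borylation with B2pin2 comes back to the route at 22 and makes step 13 unnecessary.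

Step 2 (iodo-ylide olefination). Yield and Z/E ratio can be poor. The fallback makes the Z-alkenyl halide by trans-selective cross-coupling and sets out from aldehyde 4. Dibromo-olefination (CBr4, PPh3, CH2Cl2, 0 °C) gives (2E)-7,7-dibromo-3-methylhepta-2,6-dien-1-yl acetate F1. Negishi methylation of the bromine trans to the chain (MeZnCl, PdCl2(DPEphos) cat., THF) gives (2E,6Z)-7-bromo-3-methylocta-2,6-dien-1-yl acetate F2. Copper-catalysed halogen exchange with retention (NaI, CuI, N,N′-dimethylethylenediamine, dioxane, 110 °C) comes back to the route at iodide 5, which is methanolysed to 6 as before.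

**Further compounds**
F1 | step 2 | (2E)-7,7-dibromo-3-methylhepta-2,6-dien-1-yl acetate | CC(=O)OC/C=C(\C)CCC=C(Br)Br
F2 | step 2 | (2E,6Z)-7-bromo-3-methylocta-2,6-dien-1-yl acetate | CC(=O)OC/C=C(\C)CC/C=C(/C)Br
F3 | step 14 | methyl (4S,5R,6Z,10E)-5-[(tert-butyldimethylsilyl)oxy]-3-hydroxy-6,10-dimethyl-2-methylidene-4-{[(3R)-3-methyl-4-(octadecanoyloxy)butanoyl]oxy}-12-oxododeca-6,10-dienoate (C3 epimers) | O=C/C=C(\C)CC/C=C(/C)[C@@H](O[Si](C)(C)C(C)(C)C)[C@@H](OC(=O)C[C@@H](C)COC(=O)CCCCCCCCCCCCCCCCC)C(O)C(=C)C(=O)OC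
F4 | step 14 | methyl (4S,5R,6Z,10E)-3-acetoxy-5-[(tert-butyldimethylsilyl)oxy]-6,10-dimethyl-2-methylidene-4-{[(3R)-3-methyl-4-(octadecanoyloxy)butanoyl]oxy}-12-oxododeca-6,10-dienoate (C3 epimers) | O=C/C=C(\C)CC/C=C(/C)[C@@H](O[Si](C)(C)C(C)(C)C)[C@@H](OC(=O)C[C@@H](C)COC(=O)CCCCCCCCCCCCCCCCC)C(OC(C)=O)C(=C)C(=O)OC
F5 | step 15 | ethyl (2Z,4S,5R,6Z,10E)-5-[(tert-butyldimethylsilyl)oxy]-6,10-dimethyl-4-{[(3R)-3-methyl-4-(octadecanoyloxy)butanoyl]oxy}-12-oxo-2-[(trimethylsilyl)methyl]dodeca-2,6,10-trienoate | O=C/C=C(\C)CC/C=C(/C)[C@@H](O[Si](C)(C)C(C)(C)C)[C@@H](OC(=O)C[C@@H](C)COC(=O)CCCCCCCCCCCCCCCCC)/C=C(\C[Si](C)(C)C)C(=O)OCC
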